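**Strategy**

The plan rests on cutting the isochromanone ring at both ends of its ester unit: the C1(=O)–O2 fragment, bonded to aromatic C8a and to stereocentre C3, is retrosynthetically carbon dioxide. The key step is a carboxylative lactonisation: Pd/photoredox carboxylation of an aryl bromide with CO2 gives a cesium benzoate that displaces a C3 mesylate with inversion, forming the aryl–carbonyl and O2–C3 bonds, the lactone ring and the C3 configuration in one operation. Its precursor is an open-chain bromoaryl mesyloxy tribenzyl ester whose three contiguous stereocentres derive from a trans,trans-trisubstituted butyrolactone assembled on (R)-5-(hydroxymethyl)butanolide by conjugate arylation and enolate alkylation.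

Key step: step 10

Remark: the target is made with the configuration exactly as drawn, (3S,4S) in the lactone ring and (2R) in the butanedioic acid chain; ring atoms are numbered as in 1H-isochromen-1-one (C1 carbonyl, O2, C3, C4, C4a to C8a).

**Route**

Step 1
Reactants: 1 5-bromobenzene-1,2,3-triol
Product: 2 1,2,3-tris(benzyloxy)-5-bromobenzene
Conditions: BnBr, K2CO3, DMF, 60 °C, N2
Reagents that add atoms: benzyl bromide, BrCc1ccccc1
Why: Williamson ether synthesis on the three phenoxides should give a symmetric arene whose two ring hydrogens are equivalent, which removes any regiochemical question from the later arylation.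

Step 2
Reactants: 3 (5R)-5-(hydroxymethyl)oxolan-2-one
Product: 4 (5R)-5-{[(tert-butyldiphenylsilyl)oxy]methyl}oxolan-2-one
Conditions: tBuPh2SiCl, imidazole, CH2Cl2, 0 °C to rt
Reagents that add atoms: tert-butyl(chloro)diphenylsilane, CC(C)(C)[Si](Cl)(c1ccccc1)c1ccccc1
Why: Imidazole-promoted silylation of the primary alcohol installs the bulky group that later shields one face of the butenolide, and the C5 stereocentre is untouched.

Step 3
Reactants: 4 (5R)-5-{[(tert-butyldiphenylsilyl)oxy]methyl}oxolan-2-one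
Product: 7 (5R)-5-{[(tert-butyldiphenylsilyl)oxy]methyl}furan-2(5H)-one, via α-phenylselanyl lactone 5 (not isolated), via selenoxide 6 (not isolated)
Conditions: LiN(iPr)2, THF, −78 °C; PhSeBr; then crude selenide, 30% H2O2, pyridine, CH2Cl2, 0 °C to rt
Reagents that add atoms: none
Why: α-Selenenylation of the lactone enolate followed by oxidation and selenoxide syn-elimination should give the endocyclic enoate, since only C4 carries hydrogens syn to selenium, without touching C5.

Step 4
Reactants: 2 1,2,3-tris(benzyloxy)-5-bromobenzene; 7 (5R)-5-{[(tert-butyldiphenylsilyl)oxy]methyl}furan-2(5H)-one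
Product: 11 (4S,5R)-4-[2,3,4-tris(benzyloxy)-6-bromophenyl]-5-{[(tert-butyldiphenylsilyl)oxy]methyl}oxolan-2-one, via aryllithium 8 (not isolated), via arylmagnesium bromide 9 (not isolated), via silyl ketene acetal 10 (not isolated)
Conditions: 2, LiN(iPr)2, THF, −78 °C; MgBr2·OEt2; CuBr·SMe2 (20 mol%), Me3SiCl, then 7, −78 to −40 °C; aq NH4Cl, then 1 M HCl
Reagents that add atoms: none
Why: Directed ortho-lithiation of 2 between bromine and a benzyloxy group (the only kind of ring C–H), transmetalation to magnesium to suppress aryne formation, and copper-catalysed, Me3SiCl-accelerated conjugate addition of the Grignard reagent anti to the C5 silyloxymethyl group should set C4 as (S).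

Step 5
Reactants: 11 (4S,5R)-4-[2,3,4-tris(benzyloxy)-6-bromophenyl]-5-{[(tert-butyldiphenylsilyl)oxy]methyl}oxolan-2-one; 12 methyl bromoacetate
Product: 14 methyl 2-[(3R,4S,5R)-4-[2,3,4-tris(benzyloxy)-6-bromophenyl]-5-{[(tert-butyldiphenylsilyl)oxy]methyl}-2-oxooxolan-3-yl]acetate, via lithium enolate 13 (not isolated)
Conditions: LiN(SiMe3)2, THF, −78 °C; then 12, −78 to −40 °C
Reagents that add atoms: none
Why: Enolate alkylation of a 4-substituted butyrolactone takes place anti to the C4 aryl group, setting C3 as (R), and this trans,trans arrangement is also the thermodynamic one, so any cis isomer could be equilibrated with base.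

Step 6
Reactants: 14 methyl 2-[(3R,4S,5R)-4-[2,3,4-tris(benzyloxy)-6-bromophenyl]-5-{[(tert-butyldiphenylsilyl)oxy]methyl}-2-oxooxolan-3-yl]acetate
Product: 15 methyl 2-[(3R,4S,5R)-4-[2,3,4-tris(benzyloxy)-6-bromophenyl]-5-(hydroxymethyl)-2-oxooxolan-3-yl]acetate
Conditions: Bu4NF, AcOH, THF, 0 °C to rt
Reagents that add atoms: none
Why: Fluoride-mediated desilylation, buffered with acetic acid, should free the primary alcohol without affecting the lactone, the methyl ester or the stereocentres.

Step 7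
Reactants: 15 methyl 2-[(3R,4S,5R)-4-[2,3,4-tris(benzyloxy)-6-bromophenyl]-5-(hydroxymethyl)-2-oxooxolan-3-yl]acetate
Product: 16 (2R,3S,4R)-3-[2,3,4-tris(benzyloxy)-6-bromophenyl]-4-(2-methoxy-2-oxoethyl)-5-oxooxolane-2-carboxylic acid
Conditions: TEMPO (20 mol%), PhI(OAc)2, MeCN/H2O (1:1), rt
Reagents that add atoms: water, O
Why: Nitroxyl-catalysed oxidation takes the primary alcohol through the aldehyde hydrate to the acid under near-neutral conditions that should tolerate the benzyl ethers and aryl bromide and should not epimerise the adjacent oxygenated carbon.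

Step 8
Reactants: 16 (2R,3S,4R)-3-[2,3,4-tris(benzyloxy)-6-bromophenyl]-4-(2-methoxy-2-oxoethyl)-5-oxooxolane-2-carboxylic acid
Product: 18 tribenzyl (1R,2S,3R)-2-[2,3,4-tris(benzyloxy)-6-bromophenyl]-1-hydroxybutane-1,3,4-tricarboxylate, via tricesium tricarboxylate 17 (not isolated)
Conditions: CsOH·H2O (3.0 equiv), THF/H2O, 0 °C to rt; evaporate; BnBr, DMF, 0 °C to rt
Reagents that add atoms: cesium hydroxide, [OH-].[Cs+]; benzyl bromide, BrCc1ccccc1
Why: Saponification opens the lactone by acyl–oxygen cleavage (no bond to a stereocentre is broken) and cleaves the methyl ester, and cesium carboxylate alkylation with benzyl bromide in DMF should then outpace relactonisation of the weakly nucleophilic α-hydroxy ester.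

Step 9
Reactants: 18 tribenzyl (1R,2S,3R)-2-[2,3,4-tris(benzyloxy)-6-bromophenyl]-1-hydroxybutane-1,3,4-tricarboxylate
Product: 19 tribenzyl (1R,2S,3R)-2-[2,3,4-tris(benzyloxy)-6-bromophenyl]-1-(methanesulfonyloxy)butane-1,3,4-tricarboxylate
Conditions: MsCl, Et3N, CH2Cl2, −20 °C
Reagents that add atoms: methanesulfonyl chloride, CS(=O)(=O)Cl
Why: Sulfonylation of the secondary α-hydroxy ester through the sulfene from MsCl and Et3N occurs at oxygen with retention, giving the (R)-mesylate activated for SN2 displacement by the adjacent ester.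

Step 10
Reactants: 19 tribenzyl (1R,2S,3R)-2-[2,3,4-tris(benzyloxy)-6-bromophenyl]-1-(methanesulfonyloxy)butane-1,3,4-tricarboxylate; 20 carbon dioxide
Product: 22 dibenzyl (2R)-2-[(3S,4S)-5,6,7-tris(benzyloxy)-3-(benzyloxycarbonyl)-1-oxo-3,4-dihydro-1H-isochromen-4-yl]butanedioate, via cesium benzoate 21 (not isolated)
Conditions: CO2 (1 atm), Pd(OAc)2 (5 mol%), PhXPhos (10 mol%), [Ir(ppy)2(dtbbpy)]PF6 (1 mol%), iPr2NEt, Cs2CO3, DMA, blue LEDs, rt; then 50 °C
Reagents that add atoms: none
Why: Zerovalent palladium inserts into the C8a–Br bond, the resulting arylpalladium bromide is reduced by the photoreduced iridium complex (iPr2NEt as terminal reductant) to a species nucleophilic enough to add to CO2, and the carboxylate is released as cesium benzoate 21, which then attacks C3 from the face opposite the mesylate. The closest known reaction types are the Pd/photoredox reductive carboxylation of aryl bromides with CO2 and the displacement of α-sulfonyloxy esters by cesium carboxylates, here telescoped into one carboxylative lactonisation. The isochromanone ring closes in 6-exo-tet mode. C3 is set by stereospecific inversion of the (R)-mesylate to (S), which places the C3 ester trans to the C4 side chain, while C4 and the succinate stereocentre are spectators. The step needs carboxylation only at C8a, which the bromine placed there through the symmetric arene secures, and activation of the aryl bromide without loss of the mesylate or benzyl esters, which the room-temperature conditions and the inertness of sulfonates toward zerovalent palladium should allow. It also needs O-alkylation at C3 to win over elimination toward C4, which the six-membered transition state and the SN2-activating α-ester should favour.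

Step 11
Reactants: 22 dibenzyl (2R)-2-[(3S,4S)-5,6,7-tris(benzyloxy)-3-(benzyloxycarbonyl)-1-oxo-3,4-dihydro-1H-isochromen-4-yl]butanedioate
Product: 23 (2R)-2-[(3S,4S)-3-carboxy-5,6,7-trihydroxy-1-oxo-3,4-dihydro-1H-isochromen-4-yl]butanedioic acid
Conditions: H2 (1 atm), 10% Pd/C, THF/MeOH, rt, then filtration under argon
Reagents that add atoms: none
Why: Hydrogenolysis over Pd/C should cleave all six O-benzyl groups (three aryl ethers, three esters), while the lactone C–O bond is not benzylic and no stereocentre is involved.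

**Compound list**

1 | 5-bromobenzene-1,2,3-triol | Oc1cc(Br)cc(O)c1O | starting material
2 | 1,2,3-tris(benzyloxy)-5-bromobenzene | Brc1cc(OCc2ccccc2)c(OCc2ccccc2)c(OCc2ccccc2)c1 | intermediate
3 | (5R)-5-(hydroxymethyl)oxolan-2-one | O=C1CC[C@H](CO)O1 | starting material
4 | (5R)-5-{[(tert-butyldiphenylsilyl)oxy]methyl}oxolan-2-one | O=C1CC[C@H](CO[Si](c2ccccc2)(c2ccccc2)C(C)(C)C)O1 | intermediate
5 | (5R)-5-{[(tert-butyldiphenylsilyl)oxy]methyl}-3-(phenylselanyl)oxolan-2-one, C3 epimers (not isolated) | O=C1C([Se]c2ccccc2)C[C@H](CO[Si](c2ccccc2)(c2ccccc2)C(C)(C)C)O1 | intermediate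
6 | (5R)-3-(benzeneseleninyl)-5-{[(tert-butyldiphenylsilyl)oxy]methyl}oxolan-2-one (not isolated) | O=C1C([Se](=O)c2ccccc2)C[C@H](CO[Si](c2ccccc2)(c2ccccc2)C(C)(C)C)O1 | intermediate
7 | (5R)-5-{[(tert-butyldiphenylsilyl)oxy]methyl}furan-2(5H)-one | O=C1C=C[C@H](CO[Si](c2ccccc2)(c2ccccc2)C(C)(C)C)O1 | intermediate
8 | [2,3,4-tris(benzyloxy)-6-bromophenyl]lithium (not isolated) | [Li]c1c(Br)cc(OCc2ccccc2)c(OCc2ccccc2)c1OCc1ccccc1 | intermediate
9 | [2,3,4-tris(benzyloxy)-6-bromophenyl]magnesium bromide (not isolated) | Br[Mg]c1c(Br)cc(OCc2ccccc2)c(OCc2ccccc2)c1OCc1ccccc1 | intermediate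
10 | (2R,3S)-3-[2,3,4-tris(benzyloxy)-6-bromophenyl]-2-{[(tert-butyldiphenylsilyl)oxy]methyl}-5-(trimethylsilyloxy)-2,3-dihydrofuran (not isolated) | C[Si](C)(C)OC1=C[C@@H](c2c(Br)cc(OCc3ccccc3)c(OCc3ccccc3)c2OCc2ccccc2)[C@H](CO[Si](c2ccccc2)(c2ccccc2)C(C)(C)C)O1 | intermediate
11 | (4S,5R)-4-[2,3,4-tris(benzyloxy)-6-bromophenyl]-5-{[(tert-butyldiphenylsilyl)oxy]methyl}oxolan-2-one | O=C1C[C@@H](c2c(Br)cc(OCc3ccccc3)c(OCc3ccccc3)c2OCc2ccccc2)[C@H](CO[Si](c2ccccc2)(c2ccccc2)C(C)(C)C)O1 | intermediate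
12 | methyl bromoacetate | COC(=O)CBr | starting material
13 | lithium enolate of 11 (not isolated) | [Li]OC1=C[C@@H](c2c(Br)cc(OCc3ccccc3)c(OCc3ccccc3)c2OCc2ccccc2)[C@H](CO[Si](c2ccccc2)(c2ccccc2)C(C)(C)C)O1 | intermediate
14 | methyl 2-[(3R,4S,5R)-4-[2,3,4-tris(benzyloxy)-6-bromophenyl]-5-{[(tert-butyldiphenylsilyl)oxy]methyl}-2-oxooxolan-3-yl]acetate | COC(=O)C[C@H]1C(=O)O[C@@H](CO[Si](c2ccccc2)(c2ccccc2)C(C)(C)C)[C@@H]1c1c(Br)cc(OCc2ccccc2)c(OCc2ccccc2)c1OCc1ccccc1 | intermediate
15 | methyl 2-[(3R,4S,5R)-4-[2,3,4-tris(benzyloxy)-6-bromophenyl]-5-(hydroxymethyl)-2-oxooxolan-3-yl]acetate | COC(=O)C[C@H]1C(=O)O[C@@H](CO)[C@@H]1c1c(Br)cc(OCc2ccccc2)c(OCc2ccccc2)c1OCc1ccccc1 | intermediate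
16 | (2R,3S,4R)-3-[2,3,4-tris(benzyloxy)-6-bromophenyl]-4-(2-methoxy-2-oxoethyl)-5-oxooxolane-2-carboxylic acid | COC(=O)C[C@H]1C(=O)O[C@@H](C(=O)O)[C@@H]1c1c(Br)cc(OCc2ccccc2)c(OCc2ccccc2)c1OCc1ccccc1 | intermediate
17 | tricesium (1R,2S,3R)-2-[2,3,4-tris(benzyloxy)-6-bromophenyl]-1-hydroxybutane-1,3,4-tricarboxylate (not isolated) | [Cs+].[Cs+].[Cs+].[O-]C(=O)C[C@@H](C(=O)[O-])[C@@H](c1c(Br)cc(OCc2ccccc2)c(OCc2ccccc2)c1OCc1ccccc1)[C@@H](O)C(=O)[O-] | intermediate
18 | tribenzyl (1R,2S,3R)-2-[2,3,4-tris(benzyloxy)-6-bromophenyl]-1-hydroxybutane-1,3,4-tricarboxylate | O=C(OCc1ccccc1)C[C@@H](C(=O)OCc1ccccc1)[C@@H](c1c(Br)cc(OCc2ccccc2)c(OCc2ccccc2)c1OCc1ccccc1)[C@@H](O)C(=O)OCc1ccccc1 | intermediate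
19 | tribenzyl (1R,2S,3R)-2-[2,3,4-tris(benzyloxy)-6-bromophenyl]-1-(methanesulfonyloxy)butane-1,3,4-tricarboxylate | O=C(OCc1ccccc1)C[C@@H](C(=O)OCc1ccccc1)[C@@H](c1c(Br)cc(OCc2ccccc2)c(OCc2ccccc2)c1OCc1ccccc1)[C@@H](OS(C)(=O)=O)C(=O)OCc1ccccc1 | intermediate
20 | carbon dioxide | O=C=O | starting material
21 | cesium 3,4,5-tris(benzyloxy)-2-[(1R,2S,3R)-1,3,4-tris(benzyloxycarbonyl)-1-(methanesulfonyloxy)butan-2-yl]benzoate (not isolated) | O=C(OCc1ccccc1)C[C@@H](C(=O)OCc1ccccc1)[C@@H](c1c(C(=O)[O-])cc(OCc2ccccc2)c(OCc2ccccc2)c1OCc1ccccc1)[C@@H](OS(C)(=O)=O)C(=O)OCc1ccccc1.[Cs+] | intermediate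
22 | dibenzyl (2R)-2-[(3S,4S)-5,6,7-tris(benzyloxy)-3-(benzyloxycarbonyl)-1-oxo-3,4-dihydro-1H-isochromen-4-yl]butanedioate | O=C(OCc1ccccc1)C[C@@H](C(=O)OCc1ccccc1)[C@H]1c2c(cc(OCc3ccccc3)c(OCc3ccccc3)c2OCc2ccccc2)C(=O)O[C@@H]1C(=O)OCc1ccccc1 | intermediate
23 | (2R)-2-[(3S,4S)-3-carboxy-5,6,7-trihydroxy-1-oxo-3,4-dihydro-1H-isochromen-4-yl]butanedioic acid | O=C(O)C[C@@H](C(=O)O)[C@H]1c2c(cc(O)c(O)c2O)C(=O)O[C@@H]1C(=O)O | target

**Step count and risks**

Total step count: 11. Longest linear sequence: 10 steps (from 3 through steps 2 to 11); the arene branch (step 1) joins at step 4.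

Steps most likely to fail:

1. Step 10. The mesylate may be displaced, eliminated or epimerised in the basic medium before the benzoate has formed, and protodebromination may compete with CO2 insertion. Fallback: the two bond formations are separated, setting out from 18. Silylation (tBuMe2SiOTf, 2,6-lutidine, CH2Cl2, −78 °C) would give tribenzyl (1R,2S,3R)-2-[2,3,4-tris(benzyloxy)-6-bromophenyl]-1-[(tert-butyldimethylsilyl)oxy]butane-1,3,4-tricarboxylate F1. Reductive carboxylation with CO2 (Pd(OAc)2, tBuXPhos, Et2Zn, DMA, 40 °C; acidic work-up), now free of any sensitive electrophile, would give 3,4,5-tris(benzyloxy)-2-[(1R,2S,3R)-1,3,4-tris(benzyloxycarbonyl)-1-[(tert-butyldimethylsilyl)oxy]butan-2-yl]benzoic acid F2. HF·pyridine in THF would liberate 3,4,5-tris(benzyloxy)-2-[(1R,2S,3R)-1,3,4-tris(benzyloxycarbonyl)-1-hydroxybutan-2-yl]benzoic acid F3. Mitsunobu lactonisation (PPh3, DIAD, THF, 0 °C) would then close the ring with inversion at C3 and come back to the route at 22.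

2. Step 4. Aryl transfer from the doubly ortho-substituted organocopper species may be slow, and the ortho-bromoaryl metal may lose metal bromide to an aryne or transfer a benzylic proton on warming. Fallback: the polarity of the arylation is changed, setting out from 2. Iodination (N-iodosuccinimide, cat. CF3CO2H, MeCN), which can only occur at the two equivalent positions, would give 1,2,3-tris(benzyloxy)-5-bromo-4-iodobenzene F4. A reductive Heck reaction of F4 with butenolide 7 (Pd(OAc)2, HCO2Na, Bu4NCl, DMF, 60 °C), with the C–I bond reacting before C–Br and the aryl group delivered anti to the C5 substituent, would come back to the route at 11.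

3. Step 8. The γ-hydroxy ester may relactonise with loss of benzyl alcohol during the basic alkylation, and esterification of three carboxylates may be incomplete. Fallback: esterification is moved from carboxylate alkylation to acid-promoted alkylation by a diazoalkane, setting out from 17. Cold acidification (aq HCl, 0 °C, pH 3) and extraction would give (1R,2S,3R)-2-[2,3,4-tris(benzyloxy)-6-bromophenyl]-1-hydroxybutane-1,3,4-tricarboxylic acid F5, which would be treated at once with phenyldiazomethane (Et2O/CH2Cl2, 0 °C) under neutral conditions to come back to the route at 18.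

Further compounds
F1 | step 10 | tribenzyl (1R,2S,3R)-2-[2,3,4-tris(benzyloxy)-6-bromophenyl]-1-[(tert-butyldimethylsilyl)oxy]butane-1,3,4-tricarboxylate | O=C(OCc1ccccc1)C[C@@H](C(=O)OCc1ccccc1)[C@@H](c1c(Br)cc(OCc2ccccc2)c(OCc2ccccc2)c1OCc1ccccc1)[C@@H](O[Si](C)(C)C(C)(C)C)C(=O)OCc1ccccc1
F2 | step 10 | 3,4,5-tris(benzyloxy)-2-[(1R,2S,3R)-1,3,4-tris(benzyloxycarbonyl)-1-[(tert-butyldimethylsilyl)oxy]butan-2-yl]benzoic acid | O=C(OCc1ccccc1)C[C@@H](C(=O)OCc1ccccc1)[C@@H](c1c(C(=O)O)cc(OCc2ccccc2)c(OCc2ccccc2)c1OCc1ccccc1)[C@@H](O[Si](C)(C)C(C)(C)C)C(=O)OCc1ccccc1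
F3 | step 10 | 3,4,5-tris(benzyloxy)-2-[(1R,2S,3R)-1,3,4-tris(benzyloxycarbonyl)-1-hydroxybutan-2-yl]benzoic acid | O=C(OCc1ccccc1)C[C@@H](C(=O)OCc1ccccc1)[C@@H](c1c(C(=O)O)cc(OCc2ccccc2)c(OCc2ccccc2)c1OCc1ccccc1)[C@@H](O)C(=O)OCc1ccccc1
F4 | step 4 | 1,2,3-tris(benzyloxy)-5-bromo-4-iodobenzene | Brc1cc(OCc2ccccc2)c(OCc2ccccc2)c(OCc2ccccc2)c1I
F5 | step 8 | (1R,2S,3R)-2-[2,3,4-tris(benzyloxy)-6-bromophenyl]-1-hydroxybutane-1,3,4-tricarboxylic acid | OC(=O)C[C@@H](C(=O)O)[C@@H](c1c(Br)cc(OCc2ccccc2)c(OCc2ccccc2)c1OCc1ccccc1)[C@@H](O)C(=O)O
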